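**Retrosynthetic overview**

1. Ring A is the phloroglucinol ring, ring B the central ring, rings C and D the two trihydroxyphenyl rings. The strategy rests on ring A, where the hydroxyl-bearing carbons 1 and 3 flank the ether carbon 2: carried as formyl groups they first make carbon 2 electrophilic, and a twofold Dakin oxidation then turns them into the two ring-A C–O bonds (16 → 18).
2. The ether between carbon 2 of ring A and carbon 1 of ring B is made before that by SNAr of the phenoxide of 10 on fluoride 15, which has a formyl group on each side of the C–F carbon.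
3. Ring-BCD phenol 10 follows the same logic: difluoro dialdehyde 5 takes up two molecules of phenol 6 (the aryl ethers at carbons 2 and 4 of ring B), a twofold Dakin oxidation gives symmetric diol 9, and one hydroxyl is methylated.
4. The last step cleaves the nine methyl ethers of 18 with BBr3.
5. No ring is formed; all four benzene rings are bought, and they are joined in the order B with C and D, then A.

Key step: step 9

Remark on the chemistry: the target has no stereocentre; aldehydes 1 and 11 are taken as purchased (each is also one ortho-lithiation/formylation from 2,6-difluoroanisole or 4-fluoroanisole).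

**Route**

Step 1
Reactants: 1 2,4-difluoro-3-methoxybenzaldehyde
Product: 2 1-(dimethoxymethyl)-2,4-difluoro-3-methoxybenzene
Conditions: HC(OMe)3 (neat), p-TsOH·H2O (cat.), 40 °C; Et3N quench
Reagents that add atoms: trimethyl orthoformate COC(OC)OC
Why: Acid-catalysed acetalisation of an electron-poor benzaldehyde, with the orthoformate as methoxy donor and water scavenger, masks the formyl group against butyllithium (acetal protection).

Step 2
Reactants: 2 1-(dimethoxymethyl)-2,4-difluoro-3-methoxybenzene
Product: 5 4,6-difluoro-5-methoxybenzene-1,3-dicarbaldehyde, via aryllithium 3 (not isolated), via acetal aldehyde 4 (not isolated)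
Conditions: n-BuLi, PMDTA (N,N,N',N'',N''-pentamethyldiethylenetriamine), THF, −78 °C; DMF, −78 → 0 °C; 2 M HCl, THF, rt
Reagents that add atoms: N,N-dimethylformamide CN(C)C=O; water O
Why: Acidity-controlled ortho-metalation should remove the only proton next to fluorine (it is also para to the second fluorine), the aryllithium is formylated by DMF (Bouveault-type formylation), and the acidic work-up hydrolyses the acetal.

Step 3
Reactants: 5 4,6-difluoro-5-methoxybenzene-1,3-dicarbaldehyde; 6 3,4,5-trimethoxyphenol (2.2 equiv)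
Product: 7 5-methoxy-4,6-bis(3,4,5-trimethoxyphenoxy)benzene-1,3-dicarbaldehyde
Conditions: K2CO3, DMF, rt → 50 °C, Ar
Reagents that add atoms: none
Why: Twofold SNAr (addition–elimination), in which each fluoride has one ortho and one para formyl group to stabilise the Meisenheimer adduct, so the phenoxide of 6 should displace both under mild carbonate conditions.

Step 4
Reactants: 7 5-methoxy-4,6-bis(3,4,5-trimethoxyphenoxy)benzene-1,3-dicarbaldehyde
Product: 9 5-methoxy-4,6-bis(3,4,5-trimethoxyphenoxy)benzene-1,3-diol, via ring-B diformate 8 (not isolated)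
Conditions: mCPBA (3 equiv), CH2Cl2, 0 °C → rt; aq. Na2S2O3, then aq. NaHCO3 wash; K2CO3 (cat.), MeOH, 0 °C, Ar
Reagents that add atoms: 3-chloroperoxybenzoic acid O=C(OO)c1cccc(Cl)c1
Why: Twofold Dakin-type Baeyer–Villiger oxidation, in which each formyl-bearing carbon has an ortho and a para aryloxy donor and should therefore migrate to the peracid oxygen in preference to hydride, followed by methanolysis of the aryl formates once the oxidant is destroyed.

Step 5
Reactants: 9 5-methoxy-4,6-bis(3,4,5-trimethoxyphenoxy)benzene-1,3-diol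
Product: 10 3,5-dimethoxy-2,4-bis(3,4,5-trimethoxyphenoxy)phenol
Conditions: MeI (0.6 equiv), K2CO3 (0.6 equiv), acetone, rt, Ar; unreacted 9 recovered and recycled
Reagents that add atoms: iodomethane CI
Why: Williamson O-methylation of one of two equivalent phenols with the alkylating agent as limiting reagent, a statistical desymmetrisation in which the diol left over is returned to the step.

Step 6
Reactants: 11 2-fluoro-5-methoxybenzaldehyde
Product: 12 2-(dimethoxymethyl)-1-fluoro-4-methoxybenzene
Conditions: HC(OMe)3 (neat), p-TsOH·H2O (cat.), 40 °C; Et3N quench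
Reagents that add atoms: trimethyl orthoformate COC(OC)OC
Why: Acid-catalysed acetalisation as in step 1 protects the formyl group before the second metalation (acetal protection).

Step 7
Reactants: 12 2-(dimethoxymethyl)-1-fluoro-4-methoxybenzene
Product: 15 2-fluoro-5-methoxybenzene-1,3-dicarbaldehyde, via aryllithium 13 (not isolated), via acetal aldehyde 14 (not isolated)
Conditions: n-BuLi, PMDTA, THF, −78 °C; DMF, −78 → 0 °C; 2 M HCl, THF, rt
Reagents that add atoms: N,N-dimethylformamide CN(C)C=O; water O
Why: Acidity-controlled ortho-metalation with triamine-saturated butyllithium, which is not steered by the methoxy or acetal oxygens and should remove the unhindered proton next to fluorine and not the one flanked by methoxy and acetal, followed by DMF formylation and acetal hydrolysis.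

Step 8
Reactants: 10 3,5-dimethoxy-2,4-bis(3,4,5-trimethoxyphenoxy)phenol; 15 2-fluoro-5-methoxybenzene-1,3-dicarbaldehyde
Product: 16 2-[3,5-dimethoxy-2,4-bis(3,4,5-trimethoxyphenoxy)phenoxy]-5-methoxybenzene-1,3-dicarbaldehyde
Conditions: K2CO3, DMF, rt → 40 °C, Ar
Reagents that add atoms: none
Why: SNAr at carbon 2 of ring A, whose C–F carbon is made strongly electrophilic by the two ortho formyl groups, so the phenoxide of 10 (one ortho substituent only) should give the tri-ortho-substituted diaryl ether without a metal catalyst.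

Step 9
Reactants: 16 2-[3,5-dimethoxy-2,4-bis(3,4,5-trimethoxyphenoxy)phenoxy]-5-methoxybenzene-1,3-dicarbaldehyde
Product: 18 2-[3,5-dimethoxy-2,4-bis(3,4,5-trimethoxyphenoxy)phenoxy]-5-methoxybenzene-1,3-diol, via ring-A diformate 17 (not isolated)
Conditions: mCPBA (3–4 equiv), CH2Cl2 (anhydrous, no base), 0 °C → rt; aq. Na2S2O3, then aq. NaHCO3 wash; K2CO3 (cat.), MeOH, 0 °C, Ar
Reagents that add atoms: 3-chloroperoxybenzoic acid O=C(OO)c1cccc(Cl)c1
Why: Each formyl group adds the peracid to give a Criegee peroxy hemiacetal, from which the ring-A carbon (carbon 1, then carbon 3) shifts to the proximal peroxide oxygen as 3-chlorobenzoate leaves, so that the two new ring-A C–O bonds arise as the aryl formates of 17, and catalytic carbonate in methanol then passes the formyl groups to the solvent and frees resorcinol 18. The closest known reaction is the Dakin-type Baeyer–Villiger oxidation of ortho-alkoxy- and ortho-aryloxybenzaldehydes, the usual sequel to an SNAr on a 2-fluorobenzaldehyde in diaryl ether synthesis. No ring is closed and no stereocentre is formed. The step needs aryl and not hydride migration at both aldehydes: the lone pair of the ether oxygen on carbon 2, ortho to each migrating carbon, stabilises the electron-poor migrating centre, and the anhydrous, base-free medium disfavours the hydrate and the hydride-shift path to carboxylic acids. It also needs the peracid to spare the methoxylated rings B, C and D: the electrophilic formyl groups should react faster than the arenes at 0 °C, and the phenols stay masked as formates until thiosulfate has destroyed the excess oxidant.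

Step 10
Reactants: 18 2-[3,5-dimethoxy-2,4-bis(3,4,5-trimethoxyphenoxy)phenoxy]-5-methoxybenzene-1,3-diol
Product: 19 2-[3,5-dihydroxy-2,4-bis(3,4,5-trihydroxyphenoxy)phenoxy]benzene-1,3,5-triol
Conditions: BBr3 (15 equiv), CH2Cl2, −78 °C → rt, Ar; H2O, 0 °C; Sephadex LH-20 under Ar
Reagents that add atoms: none
Why: Lewis-acid cleavage of aryl methyl ethers by BBr3 (bromide attacks the methyl group of the boron-complexed ether), which should remove all nine methyl groups and leave the three diaryl ether bonds, which offer no saturated carbon for bromide attack.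

**Compound list**

1 | 2,4-difluoro-3-methoxybenzaldehyde | COc1c(F)ccc(C=O)c1F | starting material
2 | 1-(dimethoxymethyl)-2,4-difluoro-3-methoxybenzene | COc1c(F)ccc(C(OC)OC)c1F | intermediate
3 | [5-(dimethoxymethyl)-2,4-difluoro-3-methoxyphenyl]lithium | COc1c(F)c([Li])cc(C(OC)OC)c1F | intermediate
4 | 5-(dimethoxymethyl)-2,4-difluoro-3-methoxybenzaldehyde | COc1c(F)c(C=O)cc(C(OC)OC)c1F | intermediate
5 | 4,6-difluoro-5-methoxybenzene-1,3-dicarbaldehyde | COc1c(F)c(C=O)cc(C=O)c1F | intermediate
6 | 3,4,5-trimethoxyphenol | COc1cc(O)cc(OC)c1OC | starting material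
7 | 5-methoxy-4,6-bis(3,4,5-trimethoxyphenoxy)benzene-1,3-dicarbaldehyde | COc1c(Oc2cc(OC)c(OC)c(OC)c2)c(C=O)cc(C=O)c1Oc1cc(OC)c(OC)c(OC)c1 | intermediate
8 | 5-methoxy-4,6-bis(3,4,5-trimethoxyphenoxy)-1,3-phenylene diformate | COc1c(Oc2cc(OC)c(OC)c(OC)c2)c(OC=O)cc(OC=O)c1Oc1cc(OC)c(OC)c(OC)c1 | intermediate
9 | 5-methoxy-4,6-bis(3,4,5-trimethoxyphenoxy)benzene-1,3-diol | COc1c(Oc2cc(OC)c(OC)c(OC)c2)c(O)cc(O)c1Oc1cc(OC)c(OC)c(OC)c1 | intermediate
10 | 3,5-dimethoxy-2,4-bis(3,4,5-trimethoxyphenoxy)phenol | COc1cc(O)c(Oc2cc(OC)c(OC)c(OC)c2)c(OC)c1Oc1cc(OC)c(OC)c(OC)c1 | intermediate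
11 | 2-fluoro-5-methoxybenzaldehyde | COc1ccc(F)c(C=O)c1 | starting material
12 | 2-(dimethoxymethyl)-1-fluoro-4-methoxybenzene | COc1ccc(F)c(C(OC)OC)c1 | intermediate
13 | [3-(dimethoxymethyl)-2-fluoro-5-methoxyphenyl]lithium | COc1cc([Li])c(F)c(C(OC)OC)c1 | intermediate
14 | 3-(dimethoxymethyl)-2-fluoro-5-methoxybenzaldehyde | COc1cc(C=O)c(F)c(C(OC)OC)c1 | intermediate
15 | 2-fluoro-5-methoxybenzene-1,3-dicarbaldehyde | COc1cc(C=O)c(F)c(C=O)c1 | intermediate
16 | 2-[3,5-dimethoxy-2,4-bis(3,4,5-trimethoxyphenoxy)phenoxy]-5-methoxybenzene-1,3-dicarbaldehyde | COc1cc(C=O)c(Oc2cc(OC)c(Oc3cc(OC)c(OC)c(OC)c3)c(OC)c2Oc2cc(OC)c(OC)c(OC)c2)c(C=O)c1 | intermediate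
17 | 2-[3,5-dimethoxy-2,4-bis(3,4,5-trimethoxyphenoxy)phenoxy]-5-methoxy-1,3-phenylene diformate | COc1cc(OC=O)c(Oc2cc(OC)c(Oc3cc(OC)c(OC)c(OC)c3)c(OC)c2Oc2cc(OC)c(OC)c(OC)c2)c(OC=O)c1 | intermediate
18 | 2-[3,5-dimethoxy-2,4-bis(3,4,5-trimethoxyphenoxy)phenoxy]-5-methoxybenzene-1,3-diol | COc1cc(O)c(Oc2cc(OC)c(Oc3cc(OC)c(OC)c(OC)c3)c(OC)c2Oc2cc(OC)c(OC)c(OC)c2)c(O)c1 | intermediate
19 | 2-[3,5-dihydroxy-2,4-bis(3,4,5-trihydroxyphenoxy)phenoxy]benzene-1,3,5-triol | Oc1cc(O)c(Oc2cc(O)c(Oc3cc(O)c(O)c(O)c3)c(O)c2Oc2cc(O)c(O)c(O)c2)c(O)c1 | target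

**Step count**

Total: 10 steps. Longest linear sequence: 8 steps (1, 2, 3, 4, 5, 8, 9, 10); the ring-A branch is steps 6 and 7.

**Steps most likely to fail**

Step 9. Hydride instead of aryl migration may occur at one or both aldehydes, because ring A offers only one ortho oxygen donor and carries the second formyl group meta to the migrating carbon; this would give benzoic acids. Slow oxidation of the electron-rich rings by excess peracid is the second danger. The fallback sets out from 10 and comes back at 19, and it buys the ring-A oxygens with the arene instead of making them. Phenol 10 is coupled with 2-iodo-1,3,5-trimethoxybenzene in an Ullmann diaryl ether synthesis (CuI, 2,2,6,6-tetramethylheptane-3,5-dione, Cs2CO3, NMP, 120 °C, Ar) to give 2-[3,5-dimethoxy-2,4-bis(3,4,5-trimethoxyphenoxy)phenoxy]-1,3,5-trimethoxybenzene F1. Its eleven methyl ethers are then cleaved with BBr3 under the conditions of step 10 to give 19.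

Step 7. Deprotonation may compete at the position between the methoxy and acetal groups, where lithium can be held by two oxygens, and would lead to a regioisomeric dialdehyde. The fallback sets out from 11 and comes back at 15. It replaces the methyl ether by a triisopropylsilyl ether, which does not coordinate lithium and shields both of its ortho positions, so that only the proton next to fluorine remains accessible. BBr3 (CH2Cl2, −78 → 0 °C) demethylates 11 to 2-fluoro-5-hydroxybenzaldehyde F2, and TIPSCl with imidazole in DMF gives 2-fluoro-5-(triisopropylsilyloxy)benzaldehyde F3. Trimethyl orthoformate with catalytic pyridinium tosylate gives [3-(dimethoxymethyl)-4-fluorophenoxy]triisopropylsilane F4. s-BuLi (THF, −78 °C) gives {3-(dimethoxymethyl)-2-fluoro-5-(triisopropylsilyloxy)phenyl}lithium F5, which DMF converts into 3-(dimethoxymethyl)-2-fluoro-5-(triisopropylsilyloxy)benzaldehyde F6. Dilute HCl added to the same flask (THF, rt) hydrolyses the acetal to 2-fluoro-5-(triisopropylsilyloxy)benzene-1,3-dicarbaldehyde F7. Bu4NF buffered with AcOH (THF, 0 °C) frees 2-fluoro-5-hydroxybenzene-1,3-dicarbaldehyde F8. A Mitsunobu methylation (MeOH, PPh3, diisopropyl azodicarboxylate, THF, 0 °C) then gives 15; it is chosen over a carbonate alkylation so that no free phenoxide stands beside the activated fluoride.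

Step 5. Over-methylation to the dimethyl ether and incomplete conversion may drain material through repeated recycling. The fallback sets out from 9 and comes back at 16, and it moves the desymmetrisation into the coupling. Diol 9 in threefold excess is monoarylated by fluoride 15 (K2CO3, DMF, rt, Ar) to 2-[5-hydroxy-3-methoxy-2,4-bis(3,4,5-trimethoxyphenoxy)phenoxy]-5-methoxybenzene-1,3-dicarbaldehyde F9, and the surplus of 9 is recovered. The one remaining phenol is then methylated to completion (MeI, K2CO3, acetone) to give 16.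

**Further compounds**

F1 | step 9 | 2-[3,5-dimethoxy-2,4-bis(3,4,5-trimethoxyphenoxy)phenoxy]-1,3,5-trimethoxybenzene | COc1cc(OC)c(Oc2cc(OC)c(Oc3cc(OC)c(OC)c(OC)c3)c(OC)c2Oc2cc(OC)c(OC)c(OC)c2)c(OC)c1
F2 | step 7 | 2-fluoro-5-hydroxybenzaldehyde | O=Cc1cc(O)ccc1F
F3 | step 7 | 2-fluoro-5-(triisopropylsilyloxy)benzaldehyde | CC(C)[Si](Oc1ccc(F)c(C=O)c1)(C(C)C)C(C)C
F4 | step 7 | [3-(dimethoxymethyl)-4-fluorophenoxy]triisopropylsilane | COC(OC)c1cc(O[Si](C(C)C)(C(C)C)C(C)C)ccc1F
F5 | step 7 | {3-(dimethoxymethyl)-2-fluoro-5-(triisopropylsilyloxy)phenyl}lithium | COC(OC)c1cc(O[Si](C(C)C)(C(C)C)C(C)C)cc([Li])c1F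
F6 | step 7 | 3-(dimethoxymethyl)-2-fluoro-5-(triisopropylsilyloxy)benzaldehyde | COC(OC)c1cc(O[Si](C(C)C)(C(C)C)C(C)C)cc(C=O)c1F
F7 | step 7 | 2-fluoro-5-(triisopropylsilyloxy)benzene-1,3-dicarbaldehyde | O=Cc1cc(O[Si](C(C)C)(C(C)C)C(C)C)cc(C=O)c1F
F8 | step 7 | 2-fluoro-5-hydroxybenzene-1,3-dicarbaldehyde | O=Cc1cc(O)cc(C=O)c1F
F9 | step 5 | 2-[5-hydroxy-3-methoxy-2,4-bis(3,4,5-trimethoxyphenoxy)phenoxy]-5-methoxybenzene-1,3-dicarbaldehyde | COc1cc(C=O)c(Oc2cc(O)c(Oc3cc(OC)c(OC)c(OC)c3)c(OC)c2Oc2cc(OC)c(OC)c(OC)c2)c(C=O)c1
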